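**Strategy.** The synthesis rests on the oxolane ring O–C3–C2–C1–C10 (germacrane numbering), whose fully substituted ether carbon C10 neighbours carbinol C1. This ring is not closed by etherification but grown from a four-membered one: cyclobutanone 7 (C3 carbonyl, C2, alkoxy-bearing C1, quaternary C10), made by an auxiliary-controlled dichloroketene cycloaddition, is irradiated in methanol. α-Cleavage of C3–C10 and reclosure on oxygen insert O between these atoms with retention at C10 and deliver C3 as an acetal, ready for cis-selective isopropenyl transfer. Zinc Barbier union with a vinylbutenolide, Mitsunobu angeloylation and ring-closing metathesis of the ten-membered carbocycle follow.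

Key step: step 6

Numbering and abbreviations: atom labels carry a C (C1 carbinol, C2, C3 and C10 the two ether carbons, C4=C5 ring olefin, C6 lactone carbinol, C7, C8 ester carbinol, C9, C11–C13 methylene lactone, C14/C15 methyls); compound numbers are plain. R* = (1R)-1-[2,4,6-tri(propan-2-yl)phenyl]ethyl; TBS = tert-butyldimethylsilyl.

Assumption: dichloroketene is taken to add anti to the aryl group of the s-trans enol ether conformer, so that the R auxiliary gives 1R,10S (with the opposite sense the S alcohol would be used and nothing else changes), and the zinc Barbier reaction of step 14 is taken to pass through a closed chair and give the 8S alcohol.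

## Route

Step 1
Reactants: 1 (1R)-1-(2,4,6-triisopropylphenyl)ethanol (R*OH)
Product: 2 (E)-1,2-dichloroethenyl R* ether
Conditions: KH, THF, 0 °C; trichloroethylene, −50 °C → rt
Reagents that add atoms: trichloroethylene, ClC=C(Cl)Cl
Why: the potassium alkoxide adds to dichloroacetylene formed in situ from trichloroethylene (base-mediated elimination–addition), the standard entry to 1,2-dichlorovinyl ethers, and the carbinol centre is untouched.

Step 2
Reactants: 2 (E)-1,2-dichloroethenyl R* ether; 3 tert-butyl(2-iodoethoxy)dimethylsilane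
Product: 4 4-(R*O)but-3-yn-1-yl TBS ether
Conditions: n-BuLi (2.2 equiv), THF, −78 → −40 °C; then 3, HMPA, −78 °C → rt
Reagents that add atoms: none
Why: n-BuLi converts the dichlorovinyl ether into the lithium alkoxyacetylide by elimination and Cl/Li exchange, and this acetylide is C-alkylated by the primary iodide (SN2 acetylide alkylation).

Step 3
Reactants: 4 4-(R*O)but-3-yn-1-yl TBS ether
Product: 5 (3Z)-3-methyl-4-(R*O)but-3-en-1-yl TBS ether
Conditions: MeMgBr, CuBr·SMe2, THF, −40 → −10 °C; then aq NH4Cl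
Reagents that add atoms: methylmagnesium bromide, C[Mg]Br
Why: syn-carbocupration of the ynol ether puts copper on the oxygen-bearing carbon and methyl cis to it, so protonolysis with retention gives the Z enol ether in which O1 and C9 are cis, the relationship later needed on the oxolane.

Step 4
Reactants: 5 (3Z)-3-methyl-4-(R*O)but-3-en-1-yl TBS ether
Product: 6 (3R,4S)-2,2-dichloro-4-methyl-4-[2-(TBSO)ethyl]-3-(R*O)cyclobutan-1-one
Conditions: Cl3CCOCl, Zn–Cu couple, Et2O, 20 °C
Reagents that add atoms: trichloroacetyl chloride, ClC(=O)C(Cl)(Cl)Cl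
Why: the thermal ketene–enol ether [2+2] cycloaddition is suprafacial on the olefin and regioselective (carbonyl carbon to the nucleophilic C10), so the Z relationship becomes cis C1–O/C10–C9, and the aryl group of the auxiliary blocks one face, which should set 1R,10S.

Step 5
Reactants: 6 (3R,4S)-2,2-dichloro-4-methyl-4-[2-(TBSO)ethyl]-3-(R*O)cyclobutan-1-one
Product: 7 (2S,3S)-2-methyl-2-[2-(TBSO)ethyl]-3-(R*O)cyclobutan-1-one
Conditions: Zn–Cu couple, NH4Cl, MeOH, 20 °C
Reagents that add atoms: none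
Why: zinc removes both α-chlorines (reductive dehalogenation of an α,α-dichloroketone) under buffered conditions that should not expel the β-alkoxy group.

Step 6
Reactants: 7 (2S,3S)-2-methyl-2-[2-(TBSO)ethyl]-3-(R*O)cyclobutan-1-one
Product: 9 (2S,3S)-5-methoxy-2-methyl-2-[2-(TBSO)ethyl]-3-(R*O)oxolane (both C5 epimers), via oxolan-2-ylidene carbene 8 (not isolated)
Conditions: hν (medium-pressure Hg lamp, Pyrex filter, λ > 290 nm), degassed MeOH, 15 °C
Reagents that add atoms: methanol, CO
Why: n→π* excitation of the strained ketone is followed by Norrish α-cleavage of the C3–C10 bond, the side that gives the tertiary alkyl radical, and the acyl–alkyl biradical recloses through oxygen to the cyclic oxacarbene 8, which inserts into the O–H bond of methanol. The closest known reaction type is the photochemical ring expansion of cyclobutanones to 2-alkoxytetrahydrofurans. The oxolane is not closed by a cyclization: the four-membered ring C3–C2–C1–C10 grows by one atom when the O–C10 bond forms by radical recombination inside the biradical. No ring stereocentre is created apart from the acetal carbon C3, left as a mixture because it is planarized in step 7; C10 should keep its configuration because recombination of the tethered radical pair is faster than rotation, and C1 is untouched. The step needs cleavage toward C10 rather than C2, secured by the quaternary substitution, and ring expansion rather than cycloelimination or loss of CO, favoured by ring strain, the fully substituted α-carbon and the protic solvent.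

Step 7
Reactants: 9 (2S,3S)-5-methoxy-2-methyl-2-[2-(TBSO)ethyl]-3-(R*O)oxolane; 10 potassium trifluoro(prop-1-en-2-yl)borate
Product: 11 (2S,3S,5S)-2-methyl-5-(prop-1-en-2-yl)-2-[2-(TBSO)ethyl]-3-(R*O)oxolane
Conditions: BF3·OEt2, MeCN, −40 → 0 °C
Reagents that add atoms: none
Why: BF3 ionizes the acetal to the oxolanyl oxocarbenium ion and the alkenyl group is delivered from the alkenyldifluoroborane formed in situ (alkenyltrifluoroborate addition to an acetal); the inside-attack model for five-membered oxocarbenium ions with a pseudoaxial alkoxy group two carbons from the cationic centre predicts entry cis to the C1 alkoxy group, which sets C3 as S.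

Step 8
Reactants: 11 (2S,3S,5S)-2-methyl-5-(prop-1-en-2-yl)-2-[2-(TBSO)ethyl]-3-(R*O)oxolane
Product: 12 2-[(2S,3S,5S)-2-methyl-5-(prop-1-en-2-yl)-3-(R*O)oxolan-2-yl]ethan-1-ol
Conditions: Bu4NF, THF, 0 °C → rt
Reagents that add atoms: none
Why: fluoride cleaves the primary silyl ether (desilylation) and leaves the benzylic ether and the olefin alone.

Step 9
Reactants: 12 2-[(2S,3S,5S)-2-methyl-5-(prop-1-en-2-yl)-3-(R*O)oxolan-2-yl]ethan-1-ol
Product: 13 2-[(2S,3S,5S)-2-methyl-5-(prop-1-en-2-yl)-3-(R*O)oxolan-2-yl]acetaldehyde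
Conditions: Dess–Martin periodinane, CH2Cl2, 0 °C → rt
Reagents that add atoms: none
Why: Dess–Martin oxidation takes the primary alcohol to the aldehyde under near-neutral conditions, and no centre can epimerize because C10 is quaternary.

Step 10
Reactants: 14 acrolein; 15 tert-butyldimethyl(prop-2-yn-1-yloxy)silane
Product: 16 (3R)-6-(TBSO)hex-1-en-4-yn-3-ol
Conditions: Me2Zn, ProPhenol ligand (enantiomer that gives 3R, 20 mol %), Ph3PO (cat.), toluene, 0 °C
Reagents that add atoms: none
Why: zinc–ProPhenol-catalysed enantioselective alkynylation adds the alkynylzinc 1,2 to the enal and sets the future C6 by catalyst control.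

Step 11
Reactants: 16 (3R)-6-(TBSO)hex-1-en-4-yn-3-ol
Product: 17 (3R,4Z)-5-iodo-6-(TBSO)hexa-1,4-dien-3-ol
Conditions: NaAlH2(OCH2CH2OMe)2, THF, 0 °C; then I2, −78 °C
Reagents that add atoms: iodine, [I][I]
Why: hydroxyl-directed trans-hydroalumination of the propargylic alcohol places aluminium on the distal alkyne carbon, and iodinolysis with retention gives the Z vinyl iodide with iodine cis to the carbinol.

Step 12
Reactants: 17 (3R,4Z)-5-iodo-6-(TBSO)hexa-1,4-dien-3-ol
Product: 18 (5R)-5-ethenyl-3-[(TBSO)methyl]furan-2(5H)-one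
Conditions: CO (1 atm), PdCl2(PPh3)2 (5 mol %), K2CO3, THF, 25 °C
Reagents that add atoms: carbon monoxide, [C-]#[O+]
Why: oxidative addition of zerovalent palladium into the vinyl iodide, CO insertion and capture of the acylpalladium by the cis hydroxyl (carbonylative lactonization) close the butenolide without touching the stereocentre.

Step 13
Reactants: 18 (5R)-5-ethenyl-3-[(TBSO)methyl]furan-2(5H)-one
Product: 19 (5R)-3-(bromomethyl)-5-ethenylfuran-2(5H)-one
Conditions: Ph3PBr2, CH2Cl2, 0 °C → rt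
Reagents that add atoms: dibromotriphenylphosphorane, BrP(Br)(c1ccccc1)(c1ccccc1)c1ccccc1
Why: Ph3PBr2 converts the primary allylic silyl ether directly into the bromide through an alkoxyphosphonium ion (silyl ether to bromide exchange).

Step 14
Reactants: 13 2-[(2S,3S,5S)-2-methyl-5-(prop-1-en-2-yl)-3-(R*O)oxolan-2-yl]acetaldehyde; 19 (5R)-3-(bromomethyl)-5-ethenylfuran-2(5H)-one
Product: 20 (4R,5R)-5-ethenyl-4-{(1S)-1-hydroxy-2-[(2S,3S,5S)-2-methyl-5-(prop-1-en-2-yl)-3-(R*O)oxolan-2-yl]ethyl}-3-methylideneoxolan-2-one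
Conditions: Zn dust, THF/sat. aq NH4Cl, 0 °C → rt
Reagents that add atoms: none
Why: in this zinc Barbier allylation the allylzinc from 19 attacks the aldehyde through its ring γ-carbon (SE2′) anti to the vinyl group, which gives the 6,7-trans α-methylene lactone (C7 R), and a closed chair transition state should give the 8S carbinol.

Step 15
Reactants: 20 (4R,5R)-5-ethenyl-4-{(1S)-1-hydroxy-2-[(2S,3S,5S)-2-methyl-5-(prop-1-en-2-yl)-3-(R*O)oxolan-2-yl]ethyl}-3-methylideneoxolan-2-one; 21 angelic acid, (2Z)-2-methylbut-2-enoic acid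
Product: 22 (1R)-1-[(2R,3R)-2-ethenyl-4-methylidene-5-oxooxolan-3-yl]-2-[(2S,3S,5S)-2-methyl-5-(prop-1-en-2-yl)-3-(R*O)oxolan-2-yl]ethyl (2Z)-2-methylbut-2-enoate
Conditions: PPh3, DIAD, toluene, 0 °C → rt
Reagents that add atoms: none
Why: Mitsunobu esterification inverts C8 to the required R configuration while it installs the angelate, and its neutral conditions should avoid Z to E isomerization of the acid.

Step 16
Reactants: 22 (1R)-1-[(2R,3R)-2-ethenyl-4-methylidene-5-oxooxolan-3-yl]-2-[(2S,3S,5S)-2-methyl-5-(prop-1-en-2-yl)-3-(R*O)oxolan-2-yl]ethyl (2Z)-2-methylbut-2-enoate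
Product: 23 (1S,3S,4Z,6R,7R,8R,10S)-8-angeloyloxy-3,10-epoxy-1-(R*O)germacra-4,11(13)-dien-12,6-olide
Conditions: second-generation Hoveyda–Grubbs catalyst RuCl2(H2IMes)(=CH-C6H4-2-OiPr) (15 mol %), toluene (1 mM), 80 °C
Reagents that add atoms: none
Why: ring-closing metathesis between the vinyl group (initiation site) and the isopropenyl group closes the ten-membered carbocycle, whose oxygen-bridged frame can hold only the Z olefin, while the methylene lactone and the angelate are too hindered and electron-poor to compete.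

Step 17
Reactants: 23 (1S,3S,4Z,6R,7R,8R,10S)-8-angeloyloxy-3,10-epoxy-1-(R*O)germacra-4,11(13)-dien-12,6-olide
Product: 24 (1S,3S,4Z,6R,7R,8R,10S)-8-angeloyloxy-3,10-epoxy-1-hydroxygermacra-4,11(13)-dien-12,6-olide (target)
Conditions: CF3CO2H, CH2Cl2, 0 °C
Reagents that add atoms: none
Why: acidolysis of the hindered, electron-rich benzylic ether (SN1 cleavage at the auxiliary carbon) frees the C1 hydroxyl with retention, since the C1–O bond is not broken.

## Compound list

1 | (1R)-1-(2,4,6-triisopropylphenyl)ethanol | C[C@@H](O)c1c(C(C)C)cc(C(C)C)cc1C(C)C | starting material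
2 | (E)-1,2-dichloroethenyl R* ether | C[C@@H](O/C(Cl)=C\Cl)c1c(C(C)C)cc(C(C)C)cc1C(C)C | intermediate
3 | tert-butyl(2-iodoethoxy)dimethylsilane | CC(C)(C)[Si](C)(C)OCCI | starting material
4 | 4-(R*O)but-3-yn-1-yl TBS ether | C[C@@H](OC#CCCO[Si](C)(C)C(C)(C)C)c1c(C(C)C)cc(C(C)C)cc1C(C)C | intermediate
5 | (3Z)-3-methyl-4-(R*O)but-3-en-1-yl TBS ether | C[C@@H](O/C=C(/C)CCO[Si](C)(C)C(C)(C)C)c1c(C(C)C)cc(C(C)C)cc1C(C)C | intermediate
6 | (3R,4S)-2,2-dichloro-4-methyl-4-[2-(TBSO)ethyl]-3-(R*O)cyclobutan-1-one | O=C1C(Cl)(Cl)[C@H](O[C@H](C)c2c(C(C)C)cc(C(C)C)cc2C(C)C)[C@]1(C)CCO[Si](C)(C)C(C)(C)C | intermediate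
7 | (2S,3S)-2-methyl-2-[2-(TBSO)ethyl]-3-(R*O)cyclobutan-1-one | O=C1C[C@H](O[C@H](C)c2c(C(C)C)cc(C(C)C)cc2C(C)C)[C@]1(C)CCO[Si](C)(C)C(C)(C)C | intermediate
8 | (4S,5S)-5-methyl-5-[2-(TBSO)ethyl]-4-(R*O)oxolan-2-ylidene (oxacarbene) | [C]1C[C@H](O[C@H](C)c2c(C(C)C)cc(C(C)C)cc2C(C)C)[C@](C)(CCO[Si](C)(C)C(C)(C)C)O1 | intermediate
9 | (2S,3S)-5-methoxy-2-methyl-2-[2-(TBSO)ethyl]-3-(R*O)oxolane (both C5 epimers) | COC1C[C@H](O[C@H](C)c2c(C(C)C)cc(C(C)C)cc2C(C)C)[C@](C)(CCO[Si](C)(C)C(C)(C)C)O1 | intermediate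
10 | potassium trifluoro(prop-1-en-2-yl)borate | [K+].CC(=C)[B-](F)(F)F | starting material
11 | (2S,3S,5S)-2-methyl-5-(prop-1-en-2-yl)-2-[2-(TBSO)ethyl]-3-(R*O)oxolane | C=C(C)[C@@H]1C[C@H](O[C@H](C)c2c(C(C)C)cc(C(C)C)cc2C(C)C)[C@](C)(CCO[Si](C)(C)C(C)(C)C)O1 | intermediate
12 | 2-[(2S,3S,5S)-2-methyl-5-(prop-1-en-2-yl)-3-(R*O)oxolan-2-yl]ethan-1-ol | C=C(C)[C@@H]1C[C@H](O[C@H](C)c2c(C(C)C)cc(C(C)C)cc2C(C)C)[C@](C)(CCO)O1 | intermediate
13 | 2-[(2S,3S,5S)-2-methyl-5-(prop-1-en-2-yl)-3-(R*O)oxolan-2-yl]acetaldehyde | C=C(C)[C@@H]1C[C@H](O[C@H](C)c2c(C(C)C)cc(C(C)C)cc2C(C)C)[C@](C)(CC=O)O1 | intermediate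
14 | acrolein | C=CC=O | starting material
15 | tert-butyldimethyl(prop-2-yn-1-yloxy)silane | C#CCO[Si](C)(C)C(C)(C)C | starting material
16 | (3R)-6-(TBSO)hex-1-en-4-yn-3-ol | C=C[C@@H](O)C#CCO[Si](C)(C)C(C)(C)C | intermediate
17 | (3R,4Z)-5-iodo-6-(TBSO)hexa-1,4-dien-3-ol | C=C[C@@H](O)/C=C(\I)CO[Si](C)(C)C(C)(C)C | intermediate
18 | (5R)-5-ethenyl-3-[(TBSO)methyl]furan-2(5H)-one | C=C[C@@H]1C=C(CO[Si](C)(C)C(C)(C)C)C(=O)O1 | intermediate
19 | (5R)-3-(bromomethyl)-5-ethenylfuran-2(5H)-one | C=C[C@@H]1C=C(CBr)C(=O)O1 | intermediate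
20 | (4R,5R)-5-ethenyl-4-{(1S)-1-hydroxy-2-[(2S,3S,5S)-2-methyl-5-(prop-1-en-2-yl)-3-(R*O)oxolan-2-yl]ethyl}-3-methylideneoxolan-2-one | C=C1C(=O)O[C@H](C=C)[C@H]1[C@@H](O)C[C@]2(C)O[C@H](C(C)=C)C[C@@H]2O[C@H](C)c3c(C(C)C)cc(C(C)C)cc3C(C)C | intermediate
21 | angelic acid, (2Z)-2-methylbut-2-enoic acid | C/C=C(/C)C(=O)O | starting material
22 | (1R)-1-[(2R,3R)-2-ethenyl-4-methylidene-5-oxooxolan-3-yl]-2-[(2S,3S,5S)-2-methyl-5-(prop-1-en-2-yl)-3-(R*O)oxolan-2-yl]ethyl (2Z)-2-methylbut-2-enoate | C=C1C(=O)O[C@H](C=C)[C@H]1[C@H](OC(=O)/C(C)=C\C)C[C@]2(C)O[C@H](C(C)=C)C[C@@H]2O[C@H](C)c3c(C(C)C)cc(C(C)C)cc3C(C)C | intermediate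
23 | (1S,3S,4Z,6R,7R,8R,10S)-8-angeloyloxy-3,10-epoxy-1-(R*O)germacra-4,11(13)-dien-12,6-olide | C=C1C(=O)O[C@@H]2/C=C(/C)[C@@H]3C[C@H](O[C@H](C)c4c(C(C)C)cc(C(C)C)cc4C(C)C)[C@](C)(C[C@@H](OC(=O)/C(C)=C\C)[C@@H]12)O3 | intermediate
24 | (1S,3S,4Z,6R,7R,8R,10S)-8-angeloyloxy-3,10-epoxy-1-hydroxygermacra-4,11(13)-dien-12,6-olide | C=C1C(=O)O[C@@H]2/C=C(/C)[C@@H]3C[C@H](O)[C@](C)(C[C@@H](OC(=O)/C(C)=C\C)[C@@H]12)O3 | target

## Step count and risks

Total steps: 17. Longest linear sequence: 13 (steps 1–9 and 14–17, from 1); the butenolide branch (steps 10–13) joins at step 14.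

**Step 6 (photochemical ring expansion).** What may go wrong: the acyl–alkyl biradical fragments (cycloelimination to ketene and enol ether 5, or loss of CO to a cyclopropane) faster than it recloses on oxygen. The fallback sets out from 7 and comes back at 11; it does the same one-atom expansion thermally. Baeyer–Villiger oxidation of 7 (mCPBA, NaHCO3, CH2Cl2, 0 °C) should migrate the quaternary C10 with retention and give (4S,5S)-5-methyl-5-[2-(TBSO)ethyl]-4-(R*O)oxolan-2-one F1. Reduction with iBu2AlH (−78 °C) and acetylation of the aluminium lactolate in the same flask (Ac2O, pyridine, DMAP) should give (4S,5S)-5-methyl-5-[2-(TBSO)ethyl]-4-(R*O)oxolan-2-yl acetate F2. F2 is then treated with 10 and BF3·OEt2 as in step 7 to give 11.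

**Step 7 (alkenyl transfer to the oxocarbenium ion).** What may go wrong: alkenyl transfer is slower than proton loss from the oxocarbenium ion (2,3-dihydrofuran formation) or than Lewis-acid cleavage of the benzylic ether, or the facial selectivity is poor. The fallback sets out from 9 and comes back at 11; it transfers the more nucleophilic alkynyl group first. Treatment of 9 with potassium trifluoro[(trimethylsilyl)ethynyl]borate and BF3·OEt2 (MeCN, −40 °C) should give, by the same cis-selective attack, (2S,3S,5S)-2-methyl-2-[2-(TBSO)ethyl]-3-(R*O)-5-[(trimethylsilyl)ethynyl]oxolane F3. K2CO3 in MeOH removes the alkynyl silyl group to give (2S,3S,5S)-5-ethynyl-2-methyl-2-[2-(TBSO)ethyl]-3-(R*O)oxolane F4. Zirconium-catalysed carboalumination of F4 (Me3Al, Cp2ZrCl2, CH2Cl2, then water) adds methyl to the internal alkyne carbon and gives 11.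

**Step 15 (Mitsunobu inversion at C8).** What may go wrong: the activated C8 oxygen is lost by elimination toward C7 instead of being displaced, the hindered carbinol does not react, or step 14 has delivered the other C8 epimer so that inversion is not wanted. The fallback sets out from 19 and 13 and comes back at 22; it sets C8 directly in the allylation through an open transition state. Treatment of 19 with (Bu3Sn)2 and Pd(PPh3)4 (THF) should give (5R)-5-ethenyl-3-[(tributylstannyl)methyl]furan-2(5H)-one F5. BF3·OEt2-promoted addition of F5 to 13 (CH2Cl2, −78 °C), which is syn-selective for γ-substituted allylstannanes and again anti to the vinyl group, should give (4R,5R)-5-ethenyl-4-{(1R)-1-hydroxy-2-[(2S,3S,5S)-2-methyl-5-(prop-1-en-2-yl)-3-(R*O)oxolan-2-yl]ethyl}-3-methylideneoxolan-2-one F6. Yamaguchi esterification of F6 with 21 (2,4,6-trichlorobenzoyl chloride, Et3N, then DMAP, toluene) gives 22 with retention.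

Further compounds
F1 | step 6 | (4S,5S)-5-methyl-5-[2-(TBSO)ethyl]-4-(R*O)oxolan-2-one | O=C1C[C@H](O[C@H](C)c2c(C(C)C)cc(C(C)C)cc2C(C)C)[C@](C)(CCO[Si](C)(C)C(C)(C)C)O1
F2 | step 6 | (4S,5S)-5-methyl-5-[2-(TBSO)ethyl]-4-(R*O)oxolan-2-yl acetate (both C2 epimers) | CC(=O)OC1C[C@H](O[C@H](C)c2c(C(C)C)cc(C(C)C)cc2C(C)C)[C@](C)(CCO[Si](C)(C)C(C)(C)C)O1
F3 | step 7 | (2S,3S,5S)-2-methyl-2-[2-(TBSO)ethyl]-3-(R*O)-5-[(trimethylsilyl)ethynyl]oxolane | C[Si](C)(C)C#C[C@@H]1C[C@H](O[C@H](C)c2c(C(C)C)cc(C(C)C)cc2C(C)C)[C@](C)(CCO[Si](C)(C)C(C)(C)C)O1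
F4 | step 7 | (2S,3S,5S)-5-ethynyl-2-methyl-2-[2-(TBSO)ethyl]-3-(R*O)oxolane | C#C[C@@H]1C[C@H](O[C@H](C)c2c(C(C)C)cc(C(C)C)cc2C(C)C)[C@](C)(CCO[Si](C)(C)C(C)(C)C)O1
F5 | step 15 | (5R)-5-ethenyl-3-[(tributylstannyl)methyl]furan-2(5H)-one | C=C[C@@H]1C=C(C[Sn](CCCC)(CCCC)CCCC)C(=O)O1
F6 | step 15 | (4R,5R)-5-ethenyl-4-{(1R)-1-hydroxy-2-[(2S,3S,5S)-2-methyl-5-(prop-1-en-2-yl)-3-(R*O)oxolan-2-yl]ethyl}-3-methylideneoxolan-2-one | C=C1C(=O)O[C@H](C=C)[C@H]1[C@H](O)C[C@]2(C)O[C@H](C(C)=C)C[C@@H]2O[C@H](C)c3c(C(C)C)cc(C(C)C)cc3C(C)C
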